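**Retrosynthetic overview**

1. The target, (2R,3R)-epigallocatechin 7-O-gallate, is reached last by hydrogenolysis of the six benzyl ethers of a fully assembled flavan-3-ol 7-O-gallate.
2. Key disconnection C2–C1′ (pyran C ring to pyrogallol B ring): a 3,4,5-tris(benzyloxy)phenyl group is passed from boron to C2 of a (3R)-2-ethoxychroman-3-ol that already carries the 7-O-galloyl ester and free 3-OH and 5-OH.
3. Enabling feature: C2 of the pyran ring is bonded to ring oxygen O1 (an anomeric carbon that ionises to an oxocarbenium ion), and its neighbour C3 carries a hydroxyl on the face the aryl must occupy; O3 can hold the boron and hand the aryl to C2 on that face, so both C2 anomers converge on the 2,3-cis product.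
4. The C ring (O1–C2) is closed earlier by acid transacetalisation of an (R)-α-hydroxy diethyl acetal; the A ring then has two equivalent ortho-OH groups and the gallate para, so ring closure itself fixes 5-OH versus 7-O-gallate. C4–C4a comes from Cu-catalysed opening of (R)-glycidaldehyde diethyl acetal by an aryl-metal made by directed metalation of a phloroglucinol tri-ether.
5. Ring order: A and B rings are bought as arenes (phloroglucinol, 5-bromo-1,2,3-trimethoxybenzene); the C ring is closed in step 8; the B ring is attached in step 12.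

Key step: step 12

Assumption: in the hydrolytic kinetic resolution (step 3) the (S,S)-catalyst is taken to consume the (S)-epoxide, as for terminal epoxides whose substituent outranks the ring CH2 (epichlorohydrin type); if the sense is the reverse, only the catalyst antipode changes.

**Route**

Step 1
Reactants: 1 phloroglucinol
Product: 2 3,5-bis(methoxymethoxy)phenol
Conditions: MOMCl (2.0 eq), i-Pr2NEt (2.2 eq), DMF, 0 °C → rt; chromatography
Reagents that add atoms: chloromethyl methyl ether, COCCl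
Why: Williamson-type O-alkylation of a C3-symmetric triphenol, in which the bis-ether should be the main statistical product and is separable from the mono- and tris-ethers; no stereocentre is involved.

Step 2
Reactants: 2 3,5-bis(methoxymethoxy)phenol
Product: 3 triisopropyl[3,5-bis(methoxymethoxy)phenoxy]silane
Conditions: TIPSCl (1.2 eq), imidazole (2.5 eq), DMF, rt
Reagents that add atoms: chlorotriisopropylsilane, CC(C)[Si](Cl)(C(C)C)C(C)C
Why: Silylation of the only free phenol gives a bulky, non-coordinating group that survives n-BuLi and marks the oxygen that will later carry the gallate.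

Step 3
Reactants: 4 rac-2-(diethoxymethyl)oxirane
Product: 5 (R)-2-(diethoxymethyl)oxirane
Conditions: (S,S)-(salen)Co(III)OAc (0.5 mol%), H2O (0.55 eq), THF (min.), 0 °C → rt; distillation
Reagents that add atoms: none
Why: Jacobsen hydrolytic kinetic resolution of a terminal epoxide should hydrolyse the (S)-enantiomer and leave the (R)-epoxide, whose stereocentre becomes C3 of the target.

Step 4
Reactants: 3 triisopropyl[3,5-bis(methoxymethoxy)phenoxy]silane; 5 (R)-2-(diethoxymethyl)oxirane
Product: 8 (2R)-1,1-diethoxy-3-[2,6-bis(methoxymethoxy)-4-(triisopropylsilyloxy)phenyl]propan-2-ol, via aryllithium 6 (not isolated), via arylmagnesium bromide 7 (not isolated)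
Conditions: n-BuLi (1.05 eq), THF, 0 °C; MgBr2·OEt2 (1.1 eq); CuI (10 mol%), 5 (0.8 eq), −30 → 0 °C; aq NH4Cl
Reagents that add atoms: none
Why: Directed ortho-metalation at the carbon flanked by both MOM ethers, Li→Mg transmetalation and Cu-catalysed SN2 opening of the epoxide at its CH2 terminus should form the C4–C4a bond and leave the stereocentre untouched.

Step 5
Reactants: 8 (2R)-1,1-diethoxy-3-[2,6-bis(methoxymethoxy)-4-(triisopropylsilyloxy)phenyl]propan-2-ol
Product: 9 4-[(2R)-3,3-diethoxy-2-hydroxypropyl]-3,5-bis(methoxymethoxy)phenol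
Conditions: TBAF (1.1 eq), AcOH (1.1 eq), THF, 0 °C
Reagents that add atoms: none
Why: Buffered fluoride desilylation cleaves the aryl silyl ether selectively, while the MOM ethers, the acetal and the stereocentre are inert.

Step 6
Reactants: 10 3,4,5-tris(benzyloxy)benzoic acid
Product: 11 3,4,5-tris(benzyloxy)benzoyl chloride
Conditions: (COCl)2 (1.5 eq), DMF (cat.), CH2Cl2, 0 °C → rt; evaporation
Reagents that add atoms: oxalyl chloride, ClC(=O)C(=O)Cl
Why: Acid chloride formation through Vilsmeier-type activation is routine for this electron-rich benzoic acid.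

Step 7
Reactants: 9 4-[(2R)-3,3-diethoxy-2-hydroxypropyl]-3,5-bis(methoxymethoxy)phenol; 11 3,4,5-tris(benzyloxy)benzoyl chloride
Product: 12 4-[(2R)-3,3-diethoxy-2-hydroxypropyl]-3,5-bis(methoxymethoxy)phenyl 3,4,5-tris(benzyloxy)benzoate
Conditions: Et3N (1.5 eq), CH2Cl2, −20 → 0 °C (no DMAP)
Reagents that add atoms: none
Why: Base-mediated O-acylation should take the unhindered, acidic phenol in preference to the hindered secondary alcohol, placing the galloyl ester on the future O7 while both ortho oxygens are still masked.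

Step 8
Reactants: 12 4-[(2R)-3,3-diethoxy-2-hydroxypropyl]-3,5-bis(methoxymethoxy)phenyl 3,4,5-tris(benzyloxy)benzoate
Product: 13 (2RS,3R)-2-ethoxy-3,5-dihydroxychroman-7-yl 3,4,5-tris(benzyloxy)benzoate
Conditions: HCl (0.3 M, anhydrous) in EtOH, 35 °C
Reagents that add atoms: none
Why: Acid cleavage of both MOM acetals is followed by 6-exo-trig attack of a phenol oxygen on the side-chain oxocarbenium ion (a Fischer-glycosidation-type transacetalisation); the two ortho-OH groups are equivalent, so either closure gives the same chroman with 5-OH free and the ester on O7, C3 is untouched and C2 is deliberately left as an anomeric mixture.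

Step 9
Reactants: 14 5-bromo-1,2,3-trimethoxybenzene
Product: 15 5-bromobenzene-1,2,3-triol
Conditions: BBr3 (3.5 eq), CH2Cl2, −78 °C → rt; H2O
Reagents that add atoms: none
Why: Lewis-acid cleavage of aryl methyl ethers by BBr3 is standard and leaves the aryl bromide intact.

Step 10
Reactants: 15 5-bromobenzene-1,2,3-triol
Product: 16 5-bromo-1,2,3-tris(benzyloxy)benzene
Conditions: BnBr (3.3 eq), K2CO3 (4 eq), DMF, 60 °C, N2
Reagents that add atoms: benzyl bromide, BrCc1ccccc1
Why: Williamson benzylation of the three phenols installs the groups that are removed together in the last step.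

Step 11
Reactants: 16 5-bromo-1,2,3-tris(benzyloxy)benzene
Product: 19 [3,4,5-tris(benzyloxy)phenyl]boronic acid, via aryllithium 17 (not isolated), via lithium triisopropoxyborate 18 (not isolated)
Conditions: n-BuLi (1.1 eq), THF, −78 °C; B(Oi-Pr)3 (1.5 eq), −78 °C → rt; 1 M HCl
Reagents that add atoms: triisopropyl borate, CC(C)OB(OC(C)C)OC(C)C; water, O
Why: Bromine–lithium exchange, borylation and hydrolysis fix boron at the ring position meta to two oxygens and para to the third, a position that electrophilic substitution of a pyrogallol ether would not reach.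

Step 12
Reactants: 13 (2RS,3R)-2-ethoxy-3,5-dihydroxychroman-7-yl 3,4,5-tris(benzyloxy)benzoate; 19 [3,4,5-tris(benzyloxy)phenyl]boronic acid
Product: 22 (2R,3R)-3,5-dihydroxy-2-[3,4,5-tris(benzyloxy)phenyl]chroman-7-yl 3,4,5-tris(benzyloxy)benzoate, via O3-arylboronic half-ester 20 (not isolated), via oxocarbenium borate zwitterion 21 (not isolated)
Conditions: 19 (2.5 eq), 4 Å MS, CH2Cl2, rt, 1 h; BF3·OEt2 (2.0 eq), −40 → 0 °C; aq NaHCO3
Reagents that add atoms: none
Why: Proposed new method: boronic acid 19 first esterifies the free C3–OH of 13 (20); BF3 then ionises the C2–OEt bond of either anomer to the O1-stabilised oxocarbenium ion while ethoxide or fluoride ends up on boron, which becomes a tetracoordinate ate centre (21), and the aryl group moves with its ipso carbon from boron to C2 through a five-membered cyclic transition state (C2–C3–O3–B–C-ipso), after which aqueous work-up cleaves the O3–B bond. The closest known reaction types are the Petasis borono-Mannich reaction of α-hydroxy aldehydes, the hydroxyl-directed cis-addition of aryl- and alkenylboronates to 3-hydroxy-N-acyliminium ions and the Lewis-acid coupling of organoboron reagents with chromene acetals and other O,O-acetals; new is the hydroxyl-tethered transfer to a saturated 3-hydroxychroman-2-yl cation. No ring is closed. The one new stereocentre, C2, is controlled by the existing C3 centre: the aryl is bound to O3 and can reach C2 only on the face cis to it, which gives 2R from 3R whichever anomer of 13 ionises. The step needs cis- over trans-delivery, ipso- over ortho-attack of the electron-rich arene, and arylation over self-condensation through C6/C8 of the A ring; the boron tether and the ate character of the ipso carbon should secure the first two, the deactivating 7-O-acyl group together with low temperature and an excess of 19 the third.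

Step 13
Reactants: 22 (2R,3R)-3,5-dihydroxy-2-[3,4,5-tris(benzyloxy)phenyl]chroman-7-yl 3,4,5-tris(benzyloxy)benzoate
Product: 23 (2R,3R)-epigallocatechin 7-O-gallate
Conditions: H2 (1 atm), 20% Pd(OH)2/C, THF/MeOH (1:1), rt; filtration under Ar
Reagents that add atoms: none
Why: Heterogeneous hydrogenolysis should remove all six aryl benzyl ethers under neutral conditions that leave the aryl ester, the C2–O1 bond and both stereocentres intact.

**Compound list**

1 | phloroglucinol | Oc1cc(O)cc(O)c1 | starting material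
2 | 3,5-bis(methoxymethoxy)phenol | COCOc1cc(O)cc(OCOC)c1 | intermediate
3 | triisopropyl[3,5-bis(methoxymethoxy)phenoxy]silane | COCOc1cc(OCOC)cc(O[Si](C(C)C)(C(C)C)C(C)C)c1 | intermediate
4 | rac-2-(diethoxymethyl)oxirane | CCOC(OCC)C1CO1 | starting material
5 | (R)-2-(diethoxymethyl)oxirane | CCOC(OCC)[C@H]1CO1 | intermediate
6 | [2,6-bis(methoxymethoxy)-4-(triisopropylsilyloxy)phenyl]lithium | [Li]c1c(OCOC)cc(O[Si](C(C)C)(C(C)C)C(C)C)cc1OCOC | intermediate
7 | [2,6-bis(methoxymethoxy)-4-(triisopropylsilyloxy)phenyl]magnesium bromide | Br[Mg]c1c(OCOC)cc(O[Si](C(C)C)(C(C)C)C(C)C)cc1OCOC | intermediate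
8 | (2R)-1,1-diethoxy-3-[2,6-bis(methoxymethoxy)-4-(triisopropylsilyloxy)phenyl]propan-2-ol | CCOC(OCC)[C@H](O)Cc1c(OCOC)cc(O[Si](C(C)C)(C(C)C)C(C)C)cc1OCOC | intermediate
9 | 4-[(2R)-3,3-diethoxy-2-hydroxypropyl]-3,5-bis(methoxymethoxy)phenol | CCOC(OCC)[C@H](O)Cc1c(OCOC)cc(O)cc1OCOC | intermediate
10 | 3,4,5-tris(benzyloxy)benzoic acid | OC(=O)c1cc(OCc2ccccc2)c(OCc2ccccc2)c(OCc2ccccc2)c1 | starting material
11 | 3,4,5-tris(benzyloxy)benzoyl chloride | ClC(=O)c1cc(OCc2ccccc2)c(OCc2ccccc2)c(OCc2ccccc2)c1 | intermediate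
12 | 4-[(2R)-3,3-diethoxy-2-hydroxypropyl]-3,5-bis(methoxymethoxy)phenyl 3,4,5-tris(benzyloxy)benzoate | CCOC(OCC)[C@H](O)Cc1c(OCOC)cc(OC(=O)c2cc(OCc3ccccc3)c(OCc3ccccc3)c(OCc3ccccc3)c2)cc1OCOC | intermediate
13 | (2RS,3R)-2-ethoxy-3,5-dihydroxychroman-7-yl 3,4,5-tris(benzyloxy)benzoate | O=C(Oc1cc(O)c2c(c1)OC(OCC)[C@H](O)C2)c1cc(OCc3ccccc3)c(OCc3ccccc3)c(OCc3ccccc3)c1 | intermediate
14 | 5-bromo-1,2,3-trimethoxybenzene | COc1cc(Br)cc(OC)c1OC | starting material
15 | 5-bromobenzene-1,2,3-triol | Oc1cc(Br)cc(O)c1O | intermediate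
16 | 5-bromo-1,2,3-tris(benzyloxy)benzene | Brc1cc(OCc2ccccc2)c(OCc2ccccc2)c(OCc2ccccc2)c1 | intermediate
17 | [3,4,5-tris(benzyloxy)phenyl]lithium | [Li]c1cc(OCc2ccccc2)c(OCc2ccccc2)c(OCc2ccccc2)c1 | intermediate
18 | lithium triisopropoxy[3,4,5-tris(benzyloxy)phenyl]borate | [Li+].CC(C)O[B-](OC(C)C)(OC(C)C)c1cc(OCc2ccccc2)c(OCc2ccccc2)c(OCc2ccccc2)c1 | intermediate
19 | [3,4,5-tris(benzyloxy)phenyl]boronic acid | OB(O)c1cc(OCc2ccccc2)c(OCc2ccccc2)c(OCc2ccccc2)c1 | intermediate
20 | O3-[hydroxy(3,4,5-tris(benzyloxy)phenyl)boryl] ester of 13 | O=C(Oc1cc(O)c2c(c1)OC(OCC)[C@H](OB(O)c1cc(OCc3ccccc3)c(OCc3ccccc3)c(OCc3ccccc3)c1)C2)c1cc(OCc3ccccc3)c(OCc3ccccc3)c(OCc3ccccc3)c1 | intermediate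
21 | (3R)-chroman-2-ylium O3-(aryl)(ethoxy)(hydroxy)borate zwitterion | O=C(Oc1cc(O)c2c(c1)[O+]=C[C@H](O[B-](O)(OCC)c1cc(OCc3ccccc3)c(OCc3ccccc3)c(OCc3ccccc3)c1)C2)c1cc(OCc3ccccc3)c(OCc3ccccc3)c(OCc3ccccc3)c1 | intermediate
22 | (2R,3R)-3,5-dihydroxy-2-[3,4,5-tris(benzyloxy)phenyl]chroman-7-yl 3,4,5-tris(benzyloxy)benzoate | O=C(Oc1cc(O)c2c(c1)O[C@H](c1cc(OCc3ccccc3)c(OCc3ccccc3)c(OCc3ccccc3)c1)[C@H](O)C2)c1cc(OCc3ccccc3)c(OCc3ccccc3)c(OCc3ccccc3)c1 | intermediate
23 | (2R,3R)-epigallocatechin 7-O-gallate | O=C(Oc1cc(O)c2c(c1)O[C@H](c1cc(O)c(O)c(O)c1)[C@H](O)C2)c1cc(O)c(O)c(O)c1 | target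

**Step count and risks**

Total step count: 13. Longest linear sequence: 8 steps (1, 2, 4, 5, 7, 8, 12, 13).

Steps most likely to fail:

1. Step 12 (carries the label "Proposed new method:"). The aryl may migrate too slowly from the tether, because its ipso carbon is activated only by the para oxygen, so that protodeboronation wins. The arene may instead attack through its more electron-rich ortho carbons. The oxocarbenium ion may be intercepted by C6/C8 of another A ring. Facial control would be lost if the transfer became intermolecular. Fallback (known chemistry only; sets out from 12, returns at 22): the C2–aryl bond is made by carbonyl addition and the pyran ring is closed afterwards with inversion. Silylation of 12 (TBSOTf, 2,6-lutidine, CH2Cl2, −40 °C) should give 4-[(2R)-2-(tert-butyldimethylsilyloxy)-3,3-diethoxypropyl]-3,5-bis(methoxymethoxy)phenyl 3,4,5-tris(benzyloxy)benzoate F1. Neutral acetal exchange (I2 cat., acetone, rt) should give 4-[(2R)-2-(tert-butyldimethylsilyloxy)-3-oxopropyl]-3,5-bis(methoxymethoxy)phenyl 3,4,5-tris(benzyloxy)benzoate F2. Felkin–Anh addition of 3,4,5-tris(benzyloxy)phenylmagnesium bromide (from 16 and Mg; THF, −78 °C, where the aldehyde reacts far faster than the aryl ester) should give the anti alcohol 4-[(2R,3S)-2-(tert-butyldimethylsilyloxy)-3-hydroxy-3-[3,4,5-tris(benzyloxy)phenyl]propyl]-3,5-bis(methoxymethoxy)phenyl 3,4,5-tris(benzyloxy)benzoate F3. MOM cleavage (ZnBr2, n-PrSH, CH2Cl2, 0 °C) should give 4-[(2R,3S)-2-(tert-butyldimethylsilyloxy)-3-hydroxy-3-[3,4,5-tris(benzyloxy)phenyl]propyl]-3,5-dihydroxyphenyl 3,4,5-tris(benzyloxy)benzoate F4. Intramolecular Mitsunobu etherification (PPh3, DIAD, THF, high dilution) closes O1–C2 with inversion at the benzylic carbon to (2R,3R)-3-(tert-butyldimethylsilyloxy)-5-hydroxy-2-[3,4,5-tris(benzyloxy)phenyl]chroman-7-yl 3,4,5-tris(benzyloxy)benzoate F5. HF·pyridine in THF then returns 22.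

2. Step 8. Acid-catalysed ethanolysis may remove the aryl gallate, and the methoxymethyl cation released from the MOM groups may alkylate the electron-rich A ring before ethanol traps it. Fallback (sets out from 8, returns at 23): the ring is closed before the ester is present and the 5-OH is then capped. The same acid treatment of 8 should give (2RS,3R)-2-ethoxy-7-(triisopropylsilyloxy)chroman-3,5-diol F6. Benzylation of the only phenol (BnBr, K2CO3, acetone) should give (2RS,3R)-5-(benzyloxy)-2-ethoxy-7-(triisopropylsilyloxy)chroman-3-ol F7. TBAF/AcOH should give (2RS,3R)-5-(benzyloxy)-2-ethoxychroman-3,7-diol F8. Acylation with 11 (Et3N, CH2Cl2) should give (2RS,3R)-5-(benzyloxy)-2-ethoxy-3-hydroxychroman-7-yl 3,4,5-tris(benzyloxy)benzoate F9. Arylation with 19 under the conditions of step 12 should give (2R,3R)-5-(benzyloxy)-3-hydroxy-2-[3,4,5-tris(benzyloxy)phenyl]chroman-7-yl 3,4,5-tris(benzyloxy)benzoate F10. Hydrogenolysis as in step 13 removes all seven benzyl ethers and returns 23.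

3. Step 4. The hindered, doubly ortho-substituted aryl-copper species may open the acetal-bearing epoxide too slowly or attack the acetal, and the step depends on the enantiopurity delivered by the kinetic resolution. Fallback (sets out from 3, returns at 8): a commercial enantiopure epoxide at the ester oxidation level is used and the oxidation state is adjusted afterwards. Arylmagnesium 7, made from 3 as before, should open methyl (R)-glycidate at C3 (CuI cat., THF, −40 °C) to methyl (2R)-2-hydroxy-3-[2,6-bis(methoxymethoxy)-4-(triisopropylsilyloxy)phenyl]propanoate F11. DIBAL-H (2.2 eq, CH2Cl2, −78 °C) should reduce the ester to (2R)-2-hydroxy-3-[2,6-bis(methoxymethoxy)-4-(triisopropylsilyloxy)phenyl]propanal F12. HC(OEt)3 and PPTS in EtOH then convert it into 8.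

**Further compounds**

F1 | step 12 | 4-[(2R)-2-(tert-butyldimethylsilyloxy)-3,3-diethoxypropyl]-3,5-bis(methoxymethoxy)phenyl 3,4,5-tris(benzyloxy)benzoate | CCOC(OCC)[C@H](O[Si](C)(C)C(C)(C)C)Cc1c(OCOC)cc(OC(=O)c2cc(OCc3ccccc3)c(OCc3ccccc3)c(OCc3ccccc3)c2)cc1OCOC
F2 | step 12 | 4-[(2R)-2-(tert-butyldimethylsilyloxy)-3-oxopropyl]-3,5-bis(methoxymethoxy)phenyl 3,4,5-tris(benzyloxy)benzoate | O=C[C@H](O[Si](C)(C)C(C)(C)C)Cc1c(OCOC)cc(OC(=O)c2cc(OCc3ccccc3)c(OCc3ccccc3)c(OCc3ccccc3)c2)cc1OCOC
F3 | step 12 | 4-[(2R,3S)-2-(tert-butyldimethylsilyloxy)-3-hydroxy-3-[3,4,5-tris(benzyloxy)phenyl]propyl]-3,5-bis(methoxymethoxy)phenyl 3,4,5-tris(benzyloxy)benzoate | O[C@@H](c1cc(OCc2ccccc2)c(OCc2ccccc2)c(OCc2ccccc2)c1)[C@H](O[Si](C)(C)C(C)(C)C)Cc1c(OCOC)cc(OC(=O)c2cc(OCc3ccccc3)c(OCc3ccccc3)c(OCc3ccccc3)c2)cc1OCOC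
F4 | step 12 | 4-[(2R,3S)-2-(tert-butyldimethylsilyloxy)-3-hydroxy-3-[3,4,5-tris(benzyloxy)phenyl]propyl]-3,5-dihydroxyphenyl 3,4,5-tris(benzyloxy)benzoate | O[C@@H](c1cc(OCc2ccccc2)c(OCc2ccccc2)c(OCc2ccccc2)c1)[C@H](O[Si](C)(C)C(C)(C)C)Cc1c(O)cc(OC(=O)c2cc(OCc3ccccc3)c(OCc3ccccc3)c(OCc3ccccc3)c2)cc1O
F5 | step 12 | (2R,3R)-3-(tert-butyldimethylsilyloxy)-5-hydroxy-2-[3,4,5-tris(benzyloxy)phenyl]chroman-7-yl 3,4,5-tris(benzyloxy)benzoate | O=C(Oc1cc(O)c2c(c1)O[C@H](c1cc(OCc3ccccc3)c(OCc3ccccc3)c(OCc3ccccc3)c1)[C@H](O[Si](C)(C)C(C)(C)C)C2)c1cc(OCc3ccccc3)c(OCc3ccccc3)c(OCc3ccccc3)c1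
F6 | step 8 | (2RS,3R)-2-ethoxy-7-(triisopropylsilyloxy)chroman-3,5-diol | CC(C)[Si](Oc1cc(O)c2c(c1)OC(OCC)[C@H](O)C2)(C(C)C)C(C)C
F7 | step 8 | (2RS,3R)-5-(benzyloxy)-2-ethoxy-7-(triisopropylsilyloxy)chroman-3-ol | CC(C)[Si](Oc1cc(OCc3ccccc3)c2c(c1)OC(OCC)[C@H](O)C2)(C(C)C)C(C)C
F8 | step 8 | (2RS,3R)-5-(benzyloxy)-2-ethoxychroman-3,7-diol | Oc1cc(OCc3ccccc3)c2c(c1)OC(OCC)[C@H](O)C2
F9 | step 8 | (2RS,3R)-5-(benzyloxy)-2-ethoxy-3-hydroxychroman-7-yl 3,4,5-tris(benzyloxy)benzoate | O=C(Oc1cc(OCc3ccccc3)c2c(c1)OC(OCC)[C@H](O)C2)c1cc(OCc3ccccc3)c(OCc3ccccc3)c(OCc3ccccc3)c1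
F10 | step 8 | (2R,3R)-5-(benzyloxy)-3-hydroxy-2-[3,4,5-tris(benzyloxy)phenyl]chroman-7-yl 3,4,5-tris(benzyloxy)benzoate | O=C(Oc1cc(OCc3ccccc3)c2c(c1)O[C@H](c1cc(OCc3ccccc3)c(OCc3ccccc3)c(OCc3ccccc3)c1)[C@H](O)C2)c1cc(OCc3ccccc3)c(OCc3ccccc3)c(OCc3ccccc3)c1
F11 | step 4 | methyl (2R)-2-hydroxy-3-[2,6-bis(methoxymethoxy)-4-(triisopropylsilyloxy)phenyl]propanoate | COC(=O)[C@H](O)Cc1c(OCOC)cc(O[Si](C(C)C)(C(C)C)C(C)C)cc1OCOC
F12 | step 4 | (2R)-2-hydroxy-3-[2,6-bis(methoxymethoxy)-4-(triisopropylsilyloxy)phenyl]propanal | O=C[C@H](O)Cc1c(OCOC)cc(O[Si](C(C)C)(C(C)C)C(C)C)cc1OCOC
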